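## The problem

Target 10 is a depside: a fully substituted benzoic acid (ring A) esterified with the C4 hydroxyl of methyl 2,4-dihydroxy-3,6-dimethylbenzoate (ring B). Ring A is numbered here from the carbon that carries the ester carbonyl (C1) through C2–OH, C3–CHO, C4–OH and C5–OH to C6–CH3; systematic names in the steps keep their own locants. There is no stereocentre. The task is regiocontrol on a hexasubstituted benzene and the making of an aryl ester whose acid, in the target, has two ortho substituents (C2–OH and C6–CH3). The groups that limit the reagents are the aryl ester (cleaved by alkoxides, amines and hydroxide), the aldehyde, the ring B methyl ester, and the 1,2,4-trihydroxybenzene unit of ring A, which is oxidised by air once all three hydroxyls are free. Ring B can be bought with the right substitution; its C2 hydroxyl is hydrogen-bonded to the ester and flanked on both sides, so only the C4 hydroxyl acylates. The feature that opens the route is that the C2 and C5 oxygens of ring A are para. Ring A can therefore be held as a 1,4-benzoquinone in which C6, next to the ester-bearing C1, is an acceptor carbon, and the C6 methyl group can be added last as a nucleophilic radical, after the ester has been made from an acid with only one ortho substituent.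

## Retrosynthesis

**C4 O–CH3 bond (10 from 9).** The last bond dealt with is the O–CH3 bond at C4. A free C4 hydroxyl carried through the route would put a trihydroxyarene or a hydroxyquinone into every intermediate, whereas the methyl ether comes with a commercial acid and is inert to oxidants and radicals. A benzyl ether would come off under neutral conditions, but it needs an acid that must be made and a hydrogenolysis beside an aryl aldehyde. The forward step must cleave one aryl methyl ether without touching the ring B methyl ester or the depside ester. In 9 the aldehyde oxygen is already held by the C2 hydroxyl, the situation in which BCl3 alone tends to stop, so iodide (n-Bu4NI) is added as the nucleophile. The C5 hydroxyl, which binds boron next to the ether oxygen, serves as the directing neighbour.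

**C3–CHO bond (9 from 7, through 8).** The aldehyde is introduced after all oxidative chemistry, because a formyl group would not survive tetravalent cerium or a persulfate radical reaction and would make the quinone still more electrophilic. In hydroquinone 7 exactly one hydroxyl in the whole molecule has a free ortho carbon: C2–OH, next to C3. The C5 hydroxyl is flanked by C4–OMe and C6–CH3, and the ring B hydroxyl by its ester and a methyl group. A formylation that is mechanistically ortho-specific to a phenoxide can therefore only reach C3. Hydroxymethyl compound 8 is its in-flask intermediate.

**Oxidation level (7 from 6).** No skeletal bond is cut. Quinone 6 is reduced so that ring A changes from acceptor to donor; this is what makes C3 nucleophilic for the formylation.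

**C6–CH3 bond (6 from 4 and 5), the key disconnection.** Cutting the ester of a C6-methylated acid instead would demand acylation of a phenol by a doubly ortho-substituted acid. Electrophilic methylation of a hydroquinone would go to C3, the carbon between two oxygens. In quinone 4 the polarity is reversed. C6 is β to both the C2 carbonyl and the ester and carries no donor. C3 is the electron-rich α-carbon of the vinylogous ester MeO–C4=C3–C2=O. A methyl radical made from acetic acid 5 is therefore expected at C6. The forward step must give mono-methylation at one of two C–H sites in the presence of the depside ester and the ring B phenol.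

**Quinone from arene (4 from 3).** The C2 and C5 methoxy groups of 3 are para and are removed oxidatively, the C4 methoxy group remaining as the quinone's vinylogous ester. This trades two protecting-group removals for one oxidation and produces the acceptor needed for the key step. The forward reaction must oxidise ring A and leave the less electron-rich ring B alone.

**Ester C–O bond (3 from 1 and 2).** The depside bond is cut at the acyl carbon while ring A still lacks its C6 methyl group. Acid 1 has a single ortho methoxy group and phenol 2 offers only its C4 hydroxyl, so a carbodiimide coupling suffices and no protecting group is needed. Compounds 1, 2 and 5 are commercial.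

## Roads not taken

Alternative 1: The cut is the bond between the ester oxygen and ring B C4.
- **Forward step:** 2,4,5-tris(benzyloxy)-6-methylbenzoic acid A1 is turned into its potassium salt (t-BuOK, hot toluene) and arylated on oxygen by the diaryliodonium tosylate A2. In salt A2 the iodine carries a 2,4,6-trimethoxyphenyl group and, at ring B C4, the O-benzylated ring B aryl group. The product is the fully benzylated depside A3.
- **Merits:** the bond forms at the ring B carbon, not at the carbonyl, so the two ortho substituents of acid A1 do not matter. No transition metal is needed, and the trimethoxyphenyl group of A2 is a dependable non-transferred ligand. Four benzyl ethers keep both rings of A3 quiet until a neutral hydrogenolysis, which suits the oxidisable ring A better than quinone and boron halide chemistry.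
- **Weak points:** salt A2 needs iodine at ring B C4, where commercial 2 has its hydroxyl. Electrophilic substitution does not go there (C4 is meta to the ring B oxygen and para to the ester), so the oxygen of 2 is discarded and A2 needs a longer preparation. A1 is a pentasubstituted acid that has to be assembled. C3 of A3 must still be formylated after the coupling without a free ortho hydroxyl to direct it, and four benzyl groups must then be removed beside an aryl aldehyde.
- **Comparison:** in the ester-forming step this road is at least as sound as the chosen one, and it avoids the electrophilic quinone. The chosen plan sets against this that both rings are bought, no protecting group is added, and six steps suffice.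

Alternative 2: Both bonds to the ester carbon are cut (C1–carbonyl and carbonyl–oxygen).
- **Forward step:** 1,2,5-tris(benzyloxy)-4-iodo-3-methylbenzene A4, carbon monoxide A5 and the C4 hydroxyl of 2 are joined by Pd(OAc)2, 4,5-bis(diphenylphosphino)-9,9-dimethylxanthene and Et3N to give depside A6, which keeps the free ring B hydroxyl.
- **Merits:** 2 is used as bought, as in the chosen plan. No hindered benzoic acid ever exists, because the ester carbon arrives as A5. No oxidant touches the molecule.
- **Weak points:** oxidative addition of zerovalent palladium into iodide A4, which has two ortho substituents on a very electron-rich ring, is slow. The acylpalladium intermediate must be captured by a phenol with an ortho methyl group, a weaker nucleophile than the alcohols for which such carbonylations are routine. A4 is not commercial and needs several steps with a site-selective iodination. Formylation at C3 and removal of three benzyl ethers from A6 still follow.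
- **Comparison:** this road is better in how convergently the ester carbon arrives and in ending with hydrogenolysis. It exchanges a hindered esterification for a hindered oxidative addition under a pressure of a toxic gas, and it is longer. The chosen plan meets the same steric problem by making the ester before the methyl group exists.

Alternative 3: Ring A itself is cut at C3–C4 and C5–C6.
- **Forward step:** an inverse-electron-demand Diels–Alder reaction joins the pyrone ester A7, 3-(benzyloxy)-4-(methoxycarbonyl)-2,5-dimethylphenyl 5-(benzyloxy)-3-methyl-2-oxo-2H-pyran-4-carboxylate, and the ketene silyl acetal A8, 2-(benzyloxy)-1-methoxy-1-(trimethylsilyloxy)ethene, across pyrone C3 and C6. Either alkene geometry of A8 serves, since it is lost on aromatisation. The bridged lactone would extrude its carbonyl bridge and aromatise with loss of the methoxy and silyl groups in the same operation, giving phenol A9 with C4–OH free.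
- **Merits:** every substituent of ring A is placed by the two components. The depside ester is made from a pyrone acid, not a hindered benzoic acid. The free C4 hydroxyl of A9 is exactly the ortho director needed for formylation at C3, and the end is a hydrogenolysis.
- **Weak points:** the benzyloxy-bearing nucleophilic carbon of A8 must bond to the methyl-bearing pyrone C3 of A7, not to C6. The C4 ester must thus override the usual bias of the lactone carbonyl, and that bond joins two substituted carbons. The C5 benzyloxy group makes the pyrone less electron-poor. The aryl ester must survive a nucleophilic ketene acetal and heat. A7 alone would take more steps than the whole chosen route.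
- **Comparison:** this is the most controlled way to a hexasubstituted ring and better in delivering C4–OH free. Its key-step regiochemistry is less secure than the polarity-matched radical addition, and the route is far longer; the chosen plan accepts a late ether cleavage in return.

Key step: step 3

## Route

Step 1
Reactants: 1 2,4,5-trimethoxybenzoic acid; 2 methyl 2,4-dihydroxy-3,6-dimethylbenzoate
Product: 3 3-hydroxy-4-(methoxycarbonyl)-2,5-dimethylphenyl 2,4,5-trimethoxybenzoate
Conditions: DCC (1.1 equiv), DMAP (0.1 equiv), CH2Cl2, 0 °C to rt
Reagents that add atoms: none
Why: Steglich esterification; the C4 hydroxyl of 2 is the only one that acylates, because the C2 hydroxyl is hydrogen-bonded to the methyl ester and flanked by it and by a methyl group. Acid 1 has a single ortho substituent, so acyl transfer by DMAP is not hindered.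

Step 2
Reactants: 3 3-hydroxy-4-(methoxycarbonyl)-2,5-dimethylphenyl 2,4,5-trimethoxybenzoate
Product: 4 3-hydroxy-4-(methoxycarbonyl)-2,5-dimethylphenyl 4-methoxy-3,6-dioxocyclohexa-1,4-diene-1-carboxylate
Conditions: (NH4)2Ce(NO3)6 (2.5 equiv), MeCN/H2O, 0 °C
Reagents that add atoms: water, O
Why: Oxidative demethylation of a 1,4-dimethoxyarene by tetravalent cerium: ring A is oxidised to its radical cation, water adds at the C2 and C5 carbons and methanol is lost, giving the para-quinone and leaving the C4 methoxy group as a vinylogous ester. Ring B, an acylated and ester-substituted phenol with a hydrogen-bonded hydroxyl, has a much higher oxidation potential and should be left alone at 0 °C.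

Step 3
Reactants: 4 3-hydroxy-4-(methoxycarbonyl)-2,5-dimethylphenyl 4-methoxy-3,6-dioxocyclohexa-1,4-diene-1-carboxylate; 5 acetic acid (10 equiv)
Product: 6 3-hydroxy-4-(methoxycarbonyl)-2,5-dimethylphenyl 4-methoxy-2-methyl-3,6-dioxocyclohexa-1,4-diene-1-carboxylate
Conditions: AgNO3 (0.3 equiv), (NH4)2S2O8 (1.3 equiv, added slowly as an aqueous solution), MeCN/H2O, 65 °C
Reagents that add atoms: none
Why: Silver-catalysed persulfate decarboxylative alkylation of a quinone (Jacobsen–Torssell reaction, a Minisci-type radical substitution), here with acetic acid as the methyl source. (NH4)2S2O8 oxidises monovalent silver to divalent silver, which oxidises acetate to the acetoxyl radical, and loss of CO2 gives the methyl radical. This nucleophilic radical adds to C6 of 4, the unsubstituted carbon of the C1=C6 double bond, giving a radical at C1 delocalised over the C2 carbonyl and the ester; one-electron oxidation and loss of the C6 proton restore the quinone as 6. No ring is closed and no stereocentre is formed. The step needs site selectivity between the two quinone C–H positions: C6 is β to both the ester and the C2 carbonyl and carries no donor, whereas C3 is the electron-rich α-carbon of the C4 methoxy vinylogous ester, so the polarity match sends the radical to C6. It must also stop after one methyl group: once C6 is filled only the deactivated C3–H is left, and the persulfate is kept near one equivalent and added slowly. Ring B should be spared because its only phenol is hydrogen-bonded on an acceptor-substituted ring, a much poorer partner for the radical and the oxidant than the quinone and the excess acetate. The resulting ester is flanked by the C2 carbonyl and the C6 methyl group, an arrangement that direct esterification would have had to force.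

Step 4
Reactants: 6 3-hydroxy-4-(methoxycarbonyl)-2,5-dimethylphenyl 4-methoxy-2-methyl-3,6-dioxocyclohexa-1,4-diene-1-carboxylate
Product: 7 3-hydroxy-4-(methoxycarbonyl)-2,5-dimethylphenyl 3,6-dihydroxy-4-methoxy-2-methylbenzoate
Conditions: Na2S2O4 (aq), EtOAc, rt, under argon
Reagents that add atoms: none
Why: Two-electron reduction of a quinone to its hydroquinone by dithionite in a two-phase system; esters are untouched, and the hydroquinone is the form in which C3 becomes nucleophilic.

Step 5
Reactants: 7 3-hydroxy-4-(methoxycarbonyl)-2,5-dimethylphenyl 3,6-dihydroxy-4-methoxy-2-methylbenzoate
Product: 9 3-hydroxy-4-(methoxycarbonyl)-2,5-dimethylphenyl 3-formyl-2,5-dihydroxy-4-methoxy-6-methylbenzoate, via hydroxymethyl hydroquinone 8 (not isolated)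
Conditions: MgCl2 (4 equiv), Et3N (8 equiv), (CH2O)n (8 equiv), THF, reflux, under argon; then 1 M HCl
Reagents that add atoms: paraformaldehyde (as formaldehyde), C=O
Why: Magnesium-mediated ortho-formylation of a phenol (Casnati–Skattebøl reaction): the magnesium phenoxide at C2 binds formaldehyde and delivers it to the ortho carbon C3, and 8 is oxidised to the aldehyde by hydride transfer to a second formaldehyde. Only the C2 hydroxyl of 7 has a free ortho carbon (C5–OH is flanked by C4–OMe and C6–CH3, the ring B hydroxyl by its ester and a methyl group), so the ortho-specific mechanism fixes the site. The doubly ortho-substituted aryl ester should resist the methanol set free.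

Step 6
Reactants: 9 3-hydroxy-4-(methoxycarbonyl)-2,5-dimethylphenyl 3-formyl-2,5-dihydroxy-4-methoxy-6-methylbenzoate
Product: 10 3-hydroxy-4-(methoxycarbonyl)-2,5-dimethylphenyl 3-formyl-2,4,5-trihydroxy-6-methylbenzoate
Conditions: BCl3 (4 equiv), n-Bu4NI (1.5 equiv), CH2Cl2, −78 to 0 °C; then degassed H2O
Reagents that add atoms: none
Why: Lewis acid-assisted cleavage of an aryl methyl ether: boron, held by the C5 oxygen and the neighbouring aldehyde, activates the C4 ether oxygen, and iodide removes the methyl group in an SN2 step; work-up frees the hydroxyl. The C4 oxygen is para to the C1 ester and ortho to the aldehyde, so it is a good leaving group, while methyl and aryl esters are not attacked at or below 0 °C. Degassed work-up protects the trihydroxyarene from air.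

## Compound list

1 | 2,4,5-trimethoxybenzoic acid | COc1cc(OC)c(C(=O)O)cc1OC | starting material
2 | methyl 2,4-dihydroxy-3,6-dimethylbenzoate | COC(=O)c1c(C)cc(O)c(C)c1O | starting material
3 | 3-hydroxy-4-(methoxycarbonyl)-2,5-dimethylphenyl 2,4,5-trimethoxybenzoate | COC(=O)c1c(C)cc(OC(=O)c2cc(OC)c(OC)cc2OC)c(C)c1O | intermediate
4 | 3-hydroxy-4-(methoxycarbonyl)-2,5-dimethylphenyl 4-methoxy-3,6-dioxocyclohexa-1,4-diene-1-carboxylate | COC(=O)c1c(C)cc(OC(=O)C2=CC(=O)C(OC)=CC2=O)c(C)c1O | intermediate
5 | acetic acid | CC(=O)O | starting material
6 | 3-hydroxy-4-(methoxycarbonyl)-2,5-dimethylphenyl 4-methoxy-2-methyl-3,6-dioxocyclohexa-1,4-diene-1-carboxylate | COC(=O)c1c(C)cc(OC(=O)C2=C(C)C(=O)C(OC)=CC2=O)c(C)c1O | intermediate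
7 | 3-hydroxy-4-(methoxycarbonyl)-2,5-dimethylphenyl 3,6-dihydroxy-4-methoxy-2-methylbenzoate | COC(=O)c1c(C)cc(OC(=O)c2c(C)c(O)c(OC)cc2O)c(C)c1O | intermediate
8 | 3-hydroxy-4-(methoxycarbonyl)-2,5-dimethylphenyl 2,5-dihydroxy-3-(hydroxymethyl)-4-methoxy-6-methylbenzoate | COC(=O)c1c(C)cc(OC(=O)c2c(C)c(O)c(OC)c(CO)c2O)c(C)c1O | intermediate
9 | 3-hydroxy-4-(methoxycarbonyl)-2,5-dimethylphenyl 3-formyl-2,5-dihydroxy-4-methoxy-6-methylbenzoate | COC(=O)c1c(C)cc(OC(=O)c2c(C)c(O)c(OC)c(C=O)c2O)c(C)c1O | intermediate
10 | 3-hydroxy-4-(methoxycarbonyl)-2,5-dimethylphenyl 3-formyl-2,4,5-trihydroxy-6-methylbenzoate | COC(=O)c1c(C)cc(OC(=O)c2c(C)c(O)c(O)c(C=O)c2O)c(C)c1O | target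

## Step count and risks

Total steps: 6. Longest linear sequence: 6 steps (from 1 or 2 to 10).

**Step 3 (key step).**
- What may go wrong: addition at C3 may compete with C6, or a second methylation at C3 may follow, because methyl is the least nucleophilic alkyl radical and a methoxy-bearing quinone carbon is deactivated but not inert. Water may add at C6 or hydrolyse the quinone aryl ester in hot aqueous acid, since 4 is a strongly electrophilic acylquinone. Radical generation may be inefficient, acetic acid being the least readily oxidised simple acid.
- Fallback, from 1, returning at 6: the methyl group is placed before the ester is made. Acid 1 is lithiated at C6, ortho to both the carboxylate and the C5 methoxy group, with s-BuLi and TMEDA in THF at −78 °C and quenched with iodomethane to give 3,4,6-trimethoxy-2-methylbenzoic acid F1. F1 is coupled with 2 using trifluoroacetic anhydride in toluene at rt, the classical activation for hindered depside acids, to give 3-hydroxy-4-(methoxycarbonyl)-2,5-dimethylphenyl 3,4,6-trimethoxy-2-methylbenzoate F2. Oxidation of F2 with (NH4)2Ce(NO3)6 in aqueous MeCN then gives 6. The price is the hindered esterification that the main route avoids.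

**Step 2.**
- What may go wrong: loss of chemoselectivity (oxidation or nitration of the ring B phenol by tetravalent cerium), incomplete oxidation because the ester lowers the electron density of ring A, or decomposition of the electrophilic quinone during aqueous work-up.
- Fallback, from 3, returning at 4: the two para oxygens are differentiated first. BCl3 in CH2Cl2 (−78 to 0 °C) cleaves only the C2 methyl ether, the one ortho to the ester carbonyl, giving 3-hydroxy-4-(methoxycarbonyl)-2,5-dimethylphenyl 2-hydroxy-4,5-dimethoxybenzoate F3. This para-methoxyphenol is oxidised under much milder conditions with PhI(OAc)2 in MeCN/H2O at 0 °C to give 4.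

**Step 5.**
- What may go wrong: slow formylation because the C2 phenoxide is tied into a chelate with the ester carbonyl and C3 is flanked on both sides; autoxidation of the hydroquinone magnesium salt if air enters; methanolysis of the aryl ester by the methanol formed.
- Fallback, from 7, returning at 9: Rieche formylation with Cl2CHOMe and TiCl4 in CH2Cl2 at 0 °C, then aqueous hydrolysis. This is an acid-mediated electrophilic substitution with no phenoxide, base or methanol present. Titanium bound at the C2 oxygen and the flanking C4 methoxy group direct the electrophile to C3, the position formylated in the same way in orsellinate esters. No compound outside the list is made.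

**Step 6.**
- What may go wrong: incomplete ether cleavage because the product binds boron in several chelates; on longer exposure, attack on the ring B methyl ester; oxidative degradation of the free trihydroxyarene aldehyde during work-up.
- Fallback, from 7, returning at 10: the order of the last two operations is reversed. The C4 methyl ether of 7 is cleaved before any aldehyde is present, with BBr3 in CH2Cl2 at −78 to −20 °C, to give 3-hydroxy-4-(methoxycarbonyl)-2,5-dimethylphenyl 3,4,6-trihydroxy-2-methylbenzoate F4. Rieche formylation (Cl2CHOMe, TiCl4, CH2Cl2, 0 °C) at C3, the only free carbon of ring A and now between two hydroxyls, gives 10 directly.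

## Further compounds

F1 | step 3 | 3,4,6-trimethoxy-2-methylbenzoic acid | COc1cc(OC)c(C(=O)O)c(C)c1OC
F2 | step 3 | 3-hydroxy-4-(methoxycarbonyl)-2,5-dimethylphenyl 3,4,6-trimethoxy-2-methylbenzoate | COC(=O)c1c(C)cc(OC(=O)c2c(C)c(OC)c(OC)cc2OC)c(C)c1O
F3 | step 2 | 3-hydroxy-4-(methoxycarbonyl)-2,5-dimethylphenyl 2-hydroxy-4,5-dimethoxybenzoate | COC(=O)c1c(C)cc(OC(=O)c2cc(OC)c(OC)cc2O)c(C)c1O
F0 | step 5 | none | none
F4 | step 6 | 3-hydroxy-4-(methoxycarbonyl)-2,5-dimethylphenyl 3,4,6-trihydroxy-2-methylbenzoate | COC(=O)c1c(C)cc(OC(=O)c2c(C)c(O)c(O)cc2O)c(C)c1O
A1 | alternative 1 | 2,4,5-tris(benzyloxy)-6-methylbenzoic acid | Cc1c(C(=O)O)c(OCc2ccccc2)cc(OCc2ccccc2)c1OCc1ccccc1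
A2 | alternative 1 | methyl 2-(benzyloxy)-3,6-dimethyl-4-[(2,4,6-trimethoxyphenyl)iodonio]benzoate 4-methylbenzenesulfonate | COC(=O)c1c(C)cc([I+]c2c(OC)cc(OC)cc2OC)c(C)c1OCc1ccccc1.Cc1ccc(cc1)S(=O)(=O)[O-]
A3 | alternative 1 | methyl 2-(benzyloxy)-3,6-dimethyl-4-{[2,4,5-tris(benzyloxy)-6-methylbenzoyl]oxy}benzoate | COC(=O)c1c(C)cc(OC(=O)c2c(C)c(OCc3ccccc3)c(OCc3ccccc3)cc2OCc2ccccc2)c(C)c1OCc1ccccc1
A4 | alternative 2 | 1,2,5-tris(benzyloxy)-4-iodo-3-methylbenzene | Cc1c(I)c(OCc2ccccc2)cc(OCc2ccccc2)c1OCc1ccccc1
A5 | alternative 2 | carbon monoxide | [C-]#[O+]
A6 | alternative 2 | methyl 2-hydroxy-3,6-dimethyl-4-{[2,4,5-tris(benzyloxy)-6-methylbenzoyl]oxy}benzoate | COC(=O)c1c(C)cc(OC(=O)c2c(C)c(OCc3ccccc3)c(OCc3ccccc3)cc2OCc2ccccc2)c(C)c1O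
A7 | alternative 3 | 3-(benzyloxy)-4-(methoxycarbonyl)-2,5-dimethylphenyl 5-(benzyloxy)-3-methyl-2-oxo-2H-pyran-4-carboxylate | COC(=O)c1c(C)cc(OC(=O)C2=C(C)C(=O)OC=C2OCc2ccccc2)c(C)c1OCc1ccccc1
A8 | alternative 3 | 2-(benzyloxy)-1-methoxy-1-(trimethylsilyloxy)ethene | COC(=COCc1ccccc1)O[Si](C)(C)C
A9 | alternative 3 | methyl 2-(benzyloxy)-4-{[2,5-bis(benzyloxy)-4-hydroxy-6-methylbenzoyl]oxy}-3,6-dimethylbenzoate | COC(=O)c1c(C)cc(OC(=O)c2c(C)c(OCc3ccccc3)c(O)cc2OCc2ccccc2)c(C)c1OCc1ccccc1
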